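(The readings were computed for substances that don't exist.)

| flask | substrate | reagent | free catalyst | remark | time |
|---|---|---|---|---|---|
| eta | 20 mM | 0.25 equiv | 0.1 mol% | run made earlier |  |
| beta | 20 mM | 0.38 equiv | 0.1 mol% | run made earlier |  |
| zeta | 20 mM | 0.50 equiv | 0.05 mol% | run made earlier |  |
| flask | 20 mM | 0.500 equiv | 0.1 mol% |  | 6.0 min |

| run | time / min | target / % | substrate / % |
|---|---|---|---|
| eta | 0.167 | 6.3 | 94.4 |
| eta | 0.667 | 12.9 | 81.6 |
| eta | 2.00 | 7.1 | 75.3 |
| eta | 8.00 | 1.5 | 74.7 |
| beta | 0.167 | 7.8 | 92.8 |
| beta | 0.667 | 15.8 | 73.6 |
| beta | 2.00 | 8.4 | 62.0 |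
| beta | 8.00 | 1.5 | 62.5 |
| zeta | 0.167 | 6.0 | 95.1 |
| zeta | 0.667 | 12.9 | 82.5 |
| zeta | 2.00 | 12.2 | 59.6 |
| zeta | 8.00 | 1.7 | 50.5 |

(each reading ± 0.5 percentage points)

1. time up to 6.0 min at which target stands highest
2. the amount of target, in percent of the substrate charged, at that time

1. Target in this flask comes from substrate, so I first ask how much substrate can go. Eta's substrate stops near 74.7 % of its charge with 0.25 equiv of reagent, and zeta's near 50.5 % with 0.50 equiv. So one reagent takes one substrate. Reagent is the limiting reagent, and this flask's ceiling is 0.500 of the substrate charge.

2. Target does not stay. Eta's target falls to 1.5 % of the charge between its last two readings, while its substrate stands still within the scatter. So target is a passing stock, and its top is where making equals loss.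

3. I suppose that making goes as reagent times catalyst and loss as the square of target. Then the top goes as the root of that product. Eta's top reading gives 8.16. This is my peak constant: the highest target reading over the root of reagent equivalents times catalyst fraction. Beta reads 8.11 and zeta 8.16.

4. Now the question turned round. To reach its ceiling, this flask needs a peak constant of 22.4, which is more than the one read. So I expect this flask's top at 18.2 % of the charge, near 0.667 min, where eta, beta and zeta show their top readings.

5. The forecast's numbers differ from mine: 19.2 % at 0.55 min, with a loss that “fits second order in target”.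

6. The flask gives 18.4 % at 0.698 min.

    reagent + free catalyst ⇌ catalyst intermediate A (K = 160 /M, k = 2400 /M/s)
    catalyst intermediate A → catalyst intermediate B (k = 610 /s)
    catalyst intermediate B ⇌ released group + catalyst intermediate C (K = 0.0250 M, k = 68.0 /s)
    substrate + catalyst intermediate C → catalyst intermediate D (k = 1300 /M/s)
    catalyst intermediate D → free catalyst + target (k = 2400 /s)
    target + released group → side product (k = 7.60 /M/s)

This flask's top over the same root is 8.23. The neighbour flask has 0.4 mol% of free catalyst and the same ceiling. The peak constant gives it 36.5 % of the charge, but its simulated top is 28.6 %. Its own constant is therefore 6.40, lower than the one read from eta. Its substrate ends at 50.0 %, so the part consumed matches the ceiling of 0.500. Its target stands at 1.84 % after 6.00 min.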